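A small charge, 0.44 M of X with 1.00 equiv of L, is what we propose to repeat unchanged in the next run, stopped at 4.0 min, provided the chains are long enough by then.

    X + L ⇌ D + Q (K1 = 73, k1 = 0.389 L mol⁻¹ s⁻¹)
    D → J (k2 = 6.47 × 10⁻⁵ s⁻¹)
    L → Z (k3 = 0.0177 s⁻¹)

X 0.44 M; L 1.00 equiv; time 4.0 min

- each molecule carries two end groups: a chain counts once for every two ends that are left, dead ends included; the units are half of the end groups of the two monomers charged
- a link that another step uses up counts as cut, two dead ends; so do two ends of one kind that react with each other
- run time (flask): 4.0 min

- whether the average number of monomer units in a chain (unreacted monomers counted as chains of one) reaches 3.0 by 4.0 min (yes / no)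
- average number of monomer units in a chain (unreacted monomers counted as chains of one) at 4.0 min

Each link removes two ends, and a cut link leaves them as dead ends, so the average length is the charged X divided by the charged X minus [D]. Therefore 0.293 M is the link floor, the least [D] that gives the wanted length. With nothing lost, and with [Q] equal to [D], the balance of step 1 would put [D] at 0.394 M, which is more than the floor.

But L has a second exit. At the start, step 1 (forward rate alone) uses L 9.7 times as fast as step 3, so, as a rough estimate that stretches this starting ratio over the early race, we deduct a selectivity share of 0.0412 M. If step 1 stands balanced with [D] at the floor, our estimate of [L] is 0.00804 M, and step 3 then removes L, which the way back of step 1 restores from links, at 0.008535 M min⁻¹, faster than step 2 cuts links at 0.001139 M min⁻¹. Deducting that drain over the run leaves us with [D] near 0.319 M, a length of 3.62. We would keep the charge and not run longer.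

The forecast says yes, with a length of 3.5, between 3.2 and 3.9; after an early peak, it expects [D] to fall slowly as “Q drives the reverse step and the regenerated L keeps dying”. Its length is less than ours.

The simulation gives yes and a length of 3.45, within the forecast's range, and the length reached 3.0 at 0.241 min. So we leave the charge as it is and stop at 4.0 min. At 4.00 min the flask holds 0.313 M of D, more than the link floor of 0.293 M. At 40.0 min the same flask holds 0.162 M of D, less than the floor, and the length is 1.58.

Its constants stand for no real mixture; the rest is arithmetic.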